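## Retrosynthetic overview

1. The (E,E,E)-triene is made last, at C15=C16, by Horner–Wadsworth–Emmons olefination of bicyclic aldehyde 22 with dienylphosphonate 26, because a triene would not survive the peroxidation.
2. The 1,2-dioxane (second ring) closes by intramolecular oxa-Michael addition of a C6 tertiary hydroperoxide onto butenolide 17 (first ring); the hydroperoxide comes from cobalt-catalysed hydroperoxysilylation of a 1,1-disubstituted alkene.
3. Butenolide 17 comes from adduct 13 by oxidative lactonisation and E1cB loss of the C3 benzyloxy group, a disposable relay stereocentre.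
4. Key C4–C5 bond: chelation-controlled Hosomi–Sakurai allylation of (S)-α-benzyloxy methyl ketone 8 (from L-malic acid) with 2-substituted allylsilane 12 (from methyl 10-hydroxydecanoate), which sets C4.
5. Locants used below: C1 lactone C=O, C3 peroxy CH, C4 lactone-O quaternary carbon, C6 peroxy quaternary carbon, C7–C22 side chain; the target is (3S,4S,6S).

Assumption: the cobalt peroxidation gives both C6 epimers in about 1:1 ratio, so at most half the material is usable; after ring closure in step 14 the wanted (6S)-peroxide 20 is taken to be separable on silica from its (6R)-epimer, (1S,4R,6S)-4-{9-[(tert-butyldiphenylsilyl)oxy]nonyl}-4,6-dimethyl-2,3,7-trioxabicyclo[4.3.0]nonan-8-one, which is discarded and not carried on.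

## Route

Step 1
Reactants: 1 L-malic acid
Product: 2 2-[(4S)-2,2-dimethyl-5-oxo-1,3-dioxolan-4-yl]acetic acid
Conditions: Me2C(OMe)2, PPTS (cat.), rt
Reagents that add atoms: 2,2-dimethoxypropane, COC(C)(C)OC
Why: Acid-catalysed transacetalisation ties up only the α-hydroxy acid as a five-membered dioxolanone, leaving the distal CO2H free; the stereocentre is untouched.

Step 2
Reactants: 2 2-[(4S)-2,2-dimethyl-5-oxo-1,3-dioxolan-4-yl]acetic acid
Product: 4 (3S)-3-hydroxyoxolan-2-one, via hydroxyethyl dioxolanone 3 (not isolated)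
Conditions: BH3·THF, THF, 0 °C → rt; MeOH; then TsOH (cat.), CH2Cl2, rt
Reagents that add atoms: none
Why: Chemoselective borane reduction of the free acid followed by acid-catalysed translactonisation (loss of acetone) gives the α-hydroxy-γ-butyrolactone without touching the stereocentre.

Step 3
Reactants: 4 (3S)-3-hydroxyoxolan-2-one
Product: 5 (3S)-3-(benzyloxy)oxolan-2-one
Conditions: BnOC(=NH)CCl3, TfOH (cat.), CH2Cl2/cyclohexane, rt
Reagents that add atoms: benzyl 2,2,2-trichloroacetimidate, N=C(OCc1ccccc1)C(Cl)(Cl)Cl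
Why: Acid-catalysed imidate O-benzylation avoids base, so the enolisable α-centre is not racemised.

Step 4
Reactants: 5 (3S)-3-(benzyloxy)oxolan-2-one
Product: 6 (2S)-2-(benzyloxy)-4-hydroxy-N-methoxy-N-methylbutanamide
Conditions: MeNH(OMe)·HCl, AlMe3, CH2Cl2, 0 °C → rt; aq. potassium sodium tartrate
Reagents that add atoms: N,O-dimethylhydroxylamine hydrochloride, CNOC.Cl
Why: Weinreb aminolysis of the lactone with the non-basic aluminium amide opens the ring cleanly without epimerisation.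

Step 5
Reactants: 6 (2S)-2-(benzyloxy)-4-hydroxy-N-methoxy-N-methylbutanamide
Product: 7 (2S)-2-(benzyloxy)-4-[(tert-butyldimethylsilyl)oxy]-N-methoxy-N-methylbutanamide
Conditions: TBSCl, imidazole, DMF, 0 °C → rt
Reagents that add atoms: tert-butyldimethylsilyl chloride, CC(C)(C)[Si](C)(C)Cl
Why: Immediate silylation of the primary alcohol blocks relactonisation of the γ-hydroxy amide.

Step 6
Reactants: 7 (2S)-2-(benzyloxy)-4-[(tert-butyldimethylsilyl)oxy]-N-methoxy-N-methylbutanamide
Product: 8 (3S)-3-(benzyloxy)-5-[(tert-butyldimethylsilyl)oxy]pentan-2-one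
Conditions: MeMgBr, THF, −78 → 0 °C; aq. NH4Cl
Reagents that add atoms: methylmagnesium bromide, C[Mg]Br
Why: Weinreb ketone synthesis stops at the methyl ketone through the stable magnesium chelate and does not racemise the α-alkoxy centre.

Step 7
Reactants: 9 methyl 10-hydroxydecanoate
Product: 10 methyl 10-[(tert-butyldiphenylsilyl)oxy]decanoate
Conditions: TBDPSCl, imidazole, CH2Cl2, rt
Reagents that add atoms: tert-butyldiphenylsilyl chloride, CC(C)(C)[Si](Cl)(c1ccccc1)c1ccccc1
Why: Standard silylation gives a robust, UV-active ether that survives TiCl4, the cobalt step and mild acid.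

Step 8
Reactants: 10 methyl 10-[(tert-butyldiphenylsilyl)oxy]decanoate
Product: 12 tert-butyl{[10-methylidene-11-(trimethylsilyl)undecyl]oxy}diphenylsilane, via bis(silylmethyl) carbinol 11 (not isolated)
Conditions: Me3SiCH2MgCl, CeCl3, THF, −78 °C → rt; then silica gel, CH2Cl2, rt
Reagents that add atoms: (trimethylsilyl)methylmagnesium chloride, C[Si](C)(C)C[Mg]Cl
Why: Cerium-mediated double addition to the ester and Peterson elimination of one β-silyl group (Bunnelle–Narayanan allylsilane synthesis) turns the ester carbon into C6 of a 2-substituted allylsilane.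

Step 9
Reactants: 8 (3S)-3-(benzyloxy)-5-[(tert-butyldimethylsilyl)oxy]pentan-2-one; 12 tert-butyl{[10-methylidene-11-(trimethylsilyl)undecyl]oxy}diphenylsilane
Product: 13 (3S,4S)-3-(benzyloxy)-1-[(tert-butyldimethylsilyl)oxy]-15-[(tert-butyldiphenylsilyl)oxy]-4-methyl-6-methylidenepentadecan-4-ol
Conditions: 8, TiCl4 (1.1 equiv), CH2Cl2, −78 °C; then 12 (1.3 equiv), −78 °C; aq. NaHCO3
Reagents that add atoms: none
Why: Hosomi–Sakurai allylation under Cram-chelate control: TiCl4 locks the ketone oxygen and the α-benzyloxy oxygen in a five-membered chelate and the allylsilane attacks the face opposite the C2 chain, forming the C4–C5 bond and setting C4 as S (syn to OBn).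

Step 10
Reactants: 13 (3S,4S)-3-(benzyloxy)-1-[(tert-butyldimethylsilyl)oxy]-15-[(tert-butyldiphenylsilyl)oxy]-4-methyl-6-methylidenepentadecan-4-ol
Product: 14 (3S,4S)-3-(benzyloxy)-15-[(tert-butyldiphenylsilyl)oxy]-4-methyl-6-methylidenepentadecane-1,4-diol
Conditions: PPTS (cat.), MeOH, rt
Reagents that add atoms: none
Why: Mild acid methanolysis removes the primary TBS ether selectively while the bulkier primary TBDPS ether, the benzyl ether and the alkene remain.

Step 11
Reactants: 14 (3S,4S)-3-(benzyloxy)-15-[(tert-butyldiphenylsilyl)oxy]-4-methyl-6-methylidenepentadecane-1,4-diol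
Product: 16 (4S,5S)-4-(benzyloxy)-5-{11-[(tert-butyldiphenylsilyl)oxy]-2-methylideneundecyl}-5-methyloxolan-2-one, via lactol 15 (not isolated)
Conditions: TEMPO (20 mol %), PhI(OAc)2 (2.5 equiv), CH2Cl2, rt
Reagents that add atoms: none
Why: TEMPO/PhI(OAc)2 oxidative lactonisation oxidises only the primary alcohol, the aldehyde closes onto the tertiary C4 hydroxyl and the lactol is oxidised on to the γ-lactone; no stereocentre is affected.

Step 12
Reactants: 16 (4S,5S)-4-(benzyloxy)-5-{11-[(tert-butyldiphenylsilyl)oxy]-2-methylideneundecyl}-5-methyloxolan-2-one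
Product: 17 (5S)-5-{11-[(tert-butyldiphenylsilyl)oxy]-2-methylideneundecyl}-5-methylfuran-2(5H)-one
Conditions: DBU, CH2Cl2, rt
Reagents that add atoms: none
Why: E1cB β-elimination of benzyl alcohol from the lactone enolate gives the butenolide; the relay centre C3 is erased and the quaternary C4 (no γ-hydrogen) cannot epimerise.

Step 13
Reactants: 17 (5S)-5-{11-[(tert-butyldiphenylsilyl)oxy]-2-methylideneundecyl}-5-methylfuran-2(5H)-one
Product: 18 (5S)-5-{11-[(tert-butyldiphenylsilyl)oxy]-2-methyl-2-[(triethylsilyl)peroxy]undecyl}-5-methylfuran-2(5H)-one (about 1:1 epimers at the peroxy carbon)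
Conditions: Co(thd)2 (10 mol %, thd = 2,2,6,6-tetramethylheptane-3,5-dionate), Et3SiH, O2 (1 atm), ClCH2CH2Cl, rt
Reagents that add atoms: dioxygen, O=O; triethylsilane, CC[SiH](CC)CC
Why: Mukaiyama–Isayama hydroperoxysilylation: hydrogen-atom transfer to the electron-rich 1,1-disubstituted alkene gives the tertiary C6 radical (Markovnikov), which is trapped by O2 on either face, so C6 is formed without control while the conjugated butenolide alkene reacts far more slowly.

Step 14
Reactants: 18 (5S)-5-{11-[(tert-butyldiphenylsilyl)oxy]-2-methyl-2-[(triethylsilyl)peroxy]undecyl}-5-methylfuran-2(5H)-one (epimer mixture)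
Product: 20 (1S,4S,6S)-4-{9-[(tert-butyldiphenylsilyl)oxy]nonyl}-4,6-dimethyl-2,3,7-trioxabicyclo[4.3.0]nonan-8-one, via hydroperoxide 19 (not isolated)
Conditions: HCl (cat.), MeOH, 0 °C; then Et2NH, CF3CH2OH, rt; chromatography (removes the C6 epimer)
Reagents that add atoms: none
Why: Methanolysis frees the hydroperoxide, which adds 6-exo-trig to the butenolide (intramolecular oxa-Michael addition) on the face of its tether, so C3 is set as S by the cis ring fusion dictated by C4; the (6S)-isomer 20 is separated on silica from its (6R)-epimer, which is discarded.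

Step 15
Reactants: 20 (1S,4S,6S)-4-{9-[(tert-butyldiphenylsilyl)oxy]nonyl}-4,6-dimethyl-2,3,7-trioxabicyclo[4.3.0]nonan-8-one
Product: 21 (1S,4S,6S)-4-(9-hydroxynonyl)-4,6-dimethyl-2,3,7-trioxabicyclo[4.3.0]nonan-8-one
Conditions: HF·pyridine, pyridine, THF, 0 °C → rt
Reagents that add atoms: none
Why: Buffered fluoride desilylation is acidic rather than basic, so the base-labile β-peroxy lactone and the O–O bond are preserved.

Step 16
Reactants: 21 (1S,4S,6S)-4-(9-hydroxynonyl)-4,6-dimethyl-2,3,7-trioxabicyclo[4.3.0]nonan-8-one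
Product: 22 9-[(1S,4S,6S)-4,6-dimethyl-8-oxo-2,3,7-trioxabicyclo[4.3.0]nonan-4-yl]nonanal
Conditions: Dess–Martin periodinane, NaHCO3, CH2Cl2, 0 °C → rt
Reagents that add atoms: none
Why: Dess–Martin oxidation is neutral and non-reducing, so the dialkyl peroxide and lactone survive and no over-oxidation occurs.

Step 17
Reactants: 23 (2E,4E)-hepta-2,4-dienal
Product: 24 (2E,4E)-hepta-2,4-dien-1-ol
Conditions: NaBH4, CeCl3·7H2O, MeOH, 0 °C
Reagents that add atoms: none
Why: Luche reduction gives clean 1,2-reduction of the dienal with the diene geometry retained.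

Step 18
Reactants: 24 (2E,4E)-hepta-2,4-dien-1-ol
Product: 25 (2E,4E)-1-bromohepta-2,4-diene
Conditions: PBr3, Et2O, 0 °C
Reagents that add atoms: phosphorus tribromide, BrP(Br)Br
Why: Bromination of the primary dienylic alcohol gives the thermodynamically preferred primary (E,E)-bromide.

Step 19
Reactants: 25 (2E,4E)-1-bromohepta-2,4-diene
Product: 26 diethyl [(2E,4E)-hepta-2,4-dien-1-yl]phosphonate
Conditions: P(OEt)3, neat, 110 °C
Reagents that add atoms: triethyl phosphite, CCOP(OCC)OCC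
Why: Michaelis–Arbuzov reaction of the reactive primary allylic bromide gives the dienylphosphonate with the (E,E)-diene intact.

Step 20
Reactants: 22 9-[(1S,4S,6S)-4,6-dimethyl-8-oxo-2,3,7-trioxabicyclo[4.3.0]nonan-4-yl]nonanal; 26 diethyl [(2E,4E)-hepta-2,4-dien-1-yl]phosphonate
Product: 27 (1S,4S,6S)-4-[(9E,11E,13E)-hexadeca-9,11,13-trien-1-yl]-4,6-dimethyl-2,3,7-trioxabicyclo[4.3.0]nonan-8-one (CNP0229098.1)
Conditions: 26, LiHMDS, THF/DMPU, −78 °C; then 22, −78 °C → rt
Reagents that add atoms: none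
Why: Horner–Wadsworth–Emmons olefination with the pre-formed dienylphosphonate anion gives the new C15=C16 bond with E geometry, and adding the aldehyde to a slight deficiency of base at −78 °C keeps the β-peroxy lactone away from free base.

## Compound list

1 | L-malic acid, (2S)-2-hydroxybutanedioic acid | OC(=O)C[C@H](O)C(=O)O | starting material
2 | 2-[(4S)-2,2-dimethyl-5-oxo-1,3-dioxolan-4-yl]acetic acid | CC1(C)O[C@@H](CC(=O)O)C(=O)O1 | intermediate
3 | (5S)-5-(2-hydroxyethyl)-2,2-dimethyl-1,3-dioxolan-4-one | CC1(C)O[C@@H](CCO)C(=O)O1 | intermediate (not isolated)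
4 | (3S)-3-hydroxyoxolan-2-one | O[C@H]1CCOC1=O | intermediate
5 | (3S)-3-(benzyloxy)oxolan-2-one | O=C1OCC[C@@H]1OCc1ccccc1 | intermediate
6 | (2S)-2-(benzyloxy)-4-hydroxy-N-methoxy-N-methylbutanamide | CON(C)C(=O)[C@H](CCO)OCc1ccccc1 | intermediate
7 | (2S)-2-(benzyloxy)-4-[(tert-butyldimethylsilyl)oxy]-N-methoxy-N-methylbutanamide | CON(C)C(=O)[C@H](CCO[Si](C)(C)C(C)(C)C)OCc1ccccc1 | intermediate
8 | (3S)-3-(benzyloxy)-5-[(tert-butyldimethylsilyl)oxy]pentan-2-one | CC(=O)[C@H](CCO[Si](C)(C)C(C)(C)C)OCc1ccccc1 | intermediate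
9 | methyl 10-hydroxydecanoate | COC(=O)CCCCCCCCCO | starting material
10 | methyl 10-[(tert-butyldiphenylsilyl)oxy]decanoate | COC(=O)CCCCCCCCCO[Si](c1ccccc1)(c1ccccc1)C(C)(C)C | intermediate
11 | 11-[(tert-butyldiphenylsilyl)oxy]-1-(trimethylsilyl)-2-[(trimethylsilyl)methyl]undecan-2-ol | C[Si](C)(C)CC(O)(C[Si](C)(C)C)CCCCCCCCCO[Si](c1ccccc1)(c1ccccc1)C(C)(C)C | intermediate (not isolated)
12 | tert-butyl{[10-methylidene-11-(trimethylsilyl)undecyl]oxy}diphenylsilane | C=C(C[Si](C)(C)C)CCCCCCCCCO[Si](c1ccccc1)(c1ccccc1)C(C)(C)C | intermediate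
13 | (3S,4S)-3-(benzyloxy)-1-[(tert-butyldimethylsilyl)oxy]-15-[(tert-butyldiphenylsilyl)oxy]-4-methyl-6-methylidenepentadecan-4-ol | CC(C)(C)[Si](C)(C)OCC[C@H](OCc1ccccc1)[C@@](C)(O)CC(=C)CCCCCCCCCO[Si](c1ccccc1)(c1ccccc1)C(C)(C)C | intermediate
14 | (3S,4S)-3-(benzyloxy)-15-[(tert-butyldiphenylsilyl)oxy]-4-methyl-6-methylidenepentadecane-1,4-diol | OCC[C@H](OCc1ccccc1)[C@@](C)(O)CC(=C)CCCCCCCCCO[Si](c1ccccc1)(c1ccccc1)C(C)(C)C | intermediate
15 | (4S,5S)-4-(benzyloxy)-5-{11-[(tert-butyldiphenylsilyl)oxy]-2-methylideneundecyl}-5-methyloxolan-2-ol (lactol, both anomers) | OC1C[C@H](OCc2ccccc2)[C@](C)(CC(=C)CCCCCCCCCO[Si](c2ccccc2)(c2ccccc2)C(C)(C)C)O1 | intermediate (not isolated)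
16 | (4S,5S)-4-(benzyloxy)-5-{11-[(tert-butyldiphenylsilyl)oxy]-2-methylideneundecyl}-5-methyloxolan-2-one | O=C1C[C@H](OCc2ccccc2)[C@](C)(CC(=C)CCCCCCCCCO[Si](c2ccccc2)(c2ccccc2)C(C)(C)C)O1 | intermediate
17 | (5S)-5-{11-[(tert-butyldiphenylsilyl)oxy]-2-methylideneundecyl}-5-methylfuran-2(5H)-one | O=C1C=C[C@](C)(CC(=C)CCCCCCCCCO[Si](c2ccccc2)(c2ccccc2)C(C)(C)C)O1 | intermediate
18 | (5S)-5-{11-[(tert-butyldiphenylsilyl)oxy]-2-methyl-2-[(triethylsilyl)peroxy]undecyl}-5-methylfuran-2(5H)-one, about 1:1 mixture of epimers at the peroxy carbon | O=C1C=C[C@](C)(CC(C)(OO[Si](CC)(CC)CC)CCCCCCCCCO[Si](c2ccccc2)(c2ccccc2)C(C)(C)C)O1 | intermediate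
19 | (5S)-5-{11-[(tert-butyldiphenylsilyl)oxy]-2-hydroperoxy-2-methylundecyl}-5-methylfuran-2(5H)-one, epimer mixture | O=C1C=C[C@](C)(CC(C)(OO)CCCCCCCCCO[Si](c2ccccc2)(c2ccccc2)C(C)(C)C)O1 | intermediate (not isolated)
20 | (1S,4S,6S)-4-{9-[(tert-butyldiphenylsilyl)oxy]nonyl}-4,6-dimethyl-2,3,7-trioxabicyclo[4.3.0]nonan-8-one | CC(C)(C)[Si](c1ccccc1)(c1ccccc1)OCCCCCCCCC[C@@]1(C)C[C@]2(C)OC(=O)C[C@@H]2OO1 | intermediate
21 | (1S,4S,6S)-4-(9-hydroxynonyl)-4,6-dimethyl-2,3,7-trioxabicyclo[4.3.0]nonan-8-one | OCCCCCCCCC[C@@]1(C)C[C@]2(C)OC(=O)C[C@@H]2OO1 | intermediate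
22 | 9-[(1S,4S,6S)-4,6-dimethyl-8-oxo-2,3,7-trioxabicyclo[4.3.0]nonan-4-yl]nonanal | O=CCCCCCCCC[C@@]1(C)C[C@]2(C)OC(=O)C[C@@H]2OO1 | intermediate
23 | (2E,4E)-hepta-2,4-dienal | CC/C=C/C=C/C=O | starting material
24 | (2E,4E)-hepta-2,4-dien-1-ol | CC/C=C/C=C/CO | intermediate
25 | (2E,4E)-1-bromohepta-2,4-diene | CC/C=C/C=C/CBr | intermediate
26 | diethyl [(2E,4E)-hepta-2,4-dien-1-yl]phosphonate | CC/C=C/C=C/CP(=O)(OCC)OCC | intermediate
27 | (1S,4S,6S)-4-[(9E,11E,13E)-hexadeca-9,11,13-trien-1-yl]-4,6-dimethyl-2,3,7-trioxabicyclo[4.3.0]nonan-8-one | CC/C=C/C=C/C=C/CCCCCCCC[C@@]1(C)C[C@]2(C)OC(=O)C[C@@H]2OO1 | target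

## Step count and risks

Total steps: 20. Longest linear sequence: 15 steps (steps 1–6, 9–16 and 20, from L-malic acid).

Three steps most likely to fail:

Step 9 (chelation-controlled Sakurai allylation). The methyl ketone may react sluggishly, the allylsilane may protodesilylate, or the diastereoselectivity may fall short. The fallback makes the same C4–C5 bond by a chelation-controlled Mukaiyama aldol reaction and installs the methylidene afterwards; it sets out from 10 (with 8) and returns at 13. Ester 10 is converted with MeNH(OMe)·HCl and i-PrMgCl into 10-[(tert-butyldiphenylsilyl)oxy]-N-methoxy-N-methyldecanamide F1. MeMgBr then gives 11-[(tert-butyldiphenylsilyl)oxy]undecan-2-one F2. Kinetic enolisation (LDA, Me3SiCl, −78 °C) gives tert-butyl({10-[(trimethylsilyl)oxy]undec-10-en-1-yl}oxy)diphenylsilane F3. Addition of F3 to the TiCl4 chelate of 8 at −78 °C gives (12S,13S)-13-(benzyloxy)-15-[(tert-butyldimethylsilyl)oxy]-1-[(tert-butyldiphenylsilyl)oxy]-12-hydroxy-12-methylpentadecan-10-one F4 with the same facial control. Non-basic Lombardo methylenation of the C6 ketone (Zn, CH2Br2, TiCl4), which avoids retro-aldol cleavage, then delivers 13.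

Step 13 (cobalt hydroperoxysilylation). The butenolide C=C may compete for the cobalt hydride, and C6 is formed without control, so at best half the material is the wanted epimer. The fallback removes the chemoselectivity problem by changing the order of events; it sets out from 16 and returns at 18. The same Co(thd)2/Et3SiH/O2 conditions are applied to the saturated lactone 16, which has no conjugated alkene. This gives (4S,5S)-4-(benzyloxy)-5-{11-[(tert-butyldiphenylsilyl)oxy]-2-methyl-2-[(triethylsilyl)peroxy]undecyl}-5-methyloxolan-2-one F5 (epimer mixture). DBU then eliminates benzyl alcohol to give 18. This does not cure the lack of control at C6, for which chromatographic separation of 20 from its C6 epimer in step 14 remains the only remedy.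

Step 20 (Horner–Wadsworth–Emmons triene formation). The β-peroxy lactone can ring-open by E1cB under base, and the dienyl anion may give E/Z or α/γ mixtures. The fallback builds the triene outward from the aldehyde under neutral conditions and forms C19=C20 last; it sets out from 22 and returns at 27. Wittig reaction of 22 with Ph3P=CHCHO (toluene, 80 °C) gives (2E)-11-[(1S,4S,6S)-4,6-dimethyl-8-oxo-2,3,7-trioxabicyclo[4.3.0]nonan-4-yl]undec-2-enal F6. A second Wittig reaction with the same ylide gives (2E,4E)-13-[(1S,4S,6S)-4,6-dimethyl-8-oxo-2,3,7-trioxabicyclo[4.3.0]nonan-4-yl]trideca-2,4-dienal F7. Separately, 1-phenyl-1H-tetrazole-5-thiol is alkylated with 1-bromopropane to 1-phenyl-5-(propylsulfanyl)-1H-tetrazole F8 and oxidised (H2O2, (NH4)6Mo7O24) to 1-phenyl-5-(propylsulfonyl)-1H-tetrazole F9. Julia–Kocienski olefination of F7 with the pre-formed potassium anion of F9 (KHMDS, DME, −60 °C) gives 27.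

## Further compounds

F1 | step 9 | 10-[(tert-butyldiphenylsilyl)oxy]-N-methoxy-N-methyldecanamide | CON(C)C(=O)CCCCCCCCCO[Si](c1ccccc1)(c1ccccc1)C(C)(C)C
F2 | step 9 | 11-[(tert-butyldiphenylsilyl)oxy]undecan-2-one | CC(=O)CCCCCCCCCO[Si](c1ccccc1)(c1ccccc1)C(C)(C)C
F3 | step 9 | tert-butyl({10-[(trimethylsilyl)oxy]undec-10-en-1-yl}oxy)diphenylsilane | C=C(O[Si](C)(C)C)CCCCCCCCCO[Si](c1ccccc1)(c1ccccc1)C(C)(C)C
F4 | step 9 | (12S,13S)-13-(benzyloxy)-15-[(tert-butyldimethylsilyl)oxy]-1-[(tert-butyldiphenylsilyl)oxy]-12-hydroxy-12-methylpentadecan-10-one | CC(C)(C)[Si](C)(C)OCC[C@H](OCc1ccccc1)[C@@](C)(O)CC(=O)CCCCCCCCCO[Si](c1ccccc1)(c1ccccc1)C(C)(C)C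
F5 | step 13 | (4S,5S)-4-(benzyloxy)-5-{11-[(tert-butyldiphenylsilyl)oxy]-2-methyl-2-[(triethylsilyl)peroxy]undecyl}-5-methyloxolan-2-one (epimers at the peroxy carbon) | O=C1C[C@H](OCc2ccccc2)[C@](C)(CC(C)(OO[Si](CC)(CC)CC)CCCCCCCCCO[Si](c2ccccc2)(c2ccccc2)C(C)(C)C)O1
F6 | step 20 | (2E)-11-[(1S,4S,6S)-4,6-dimethyl-8-oxo-2,3,7-trioxabicyclo[4.3.0]nonan-4-yl]undec-2-enal | O=C/C=C/CCCCCCCC[C@@]1(C)C[C@]2(C)OC(=O)C[C@@H]2OO1
F7 | step 20 | (2E,4E)-13-[(1S,4S,6S)-4,6-dimethyl-8-oxo-2,3,7-trioxabicyclo[4.3.0]nonan-4-yl]trideca-2,4-dienal | O=C/C=C/C=C/CCCCCCCC[C@@]1(C)C[C@]2(C)OC(=O)C[C@@H]2OO1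
F8 | step 20 | 1-phenyl-5-(propylsulfanyl)-1H-tetrazole | CCCSc1nnnn1-c1ccccc1
F9 | step 20 | 1-phenyl-5-(propylsulfonyl)-1H-tetrazole | CCCS(=O)(=O)c1nnnn1-c1ccccc1
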